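**What is asked.** The flask put 4 questions, and the first is where its target stands at the last reading time. The flask's run so far is eta; gamma differs from it in the charge of third substrate.

| setting | eta | gamma | flask |
|---|---|---|---|
| starting material | 10 mM | 10 mM | 10 mM |
| partner | 7 mM | 7 mM | 7.00 mM |
| second substrate | 50 mM | 50 mM | 50.0 mM |
| third substrate | 10 mM | 15 mM | 10.0 mM |
| protic impurity | 5 mM | 5 mM | 5.00 mM |
| temperature | 70 °C | 70 °C | 70 °C |
| remark | the very flask that is asked about, followed so far | run made earlier |  |
| time |  |  | 8.0 d |

| run | time / d | target / % |
|---|---|---|
| eta | 0.625 | 28 |
| eta | 2.08 | 28 |
| eta | 4.00 | 20 |
| eta | 6.00 | 11 |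
| eta | 8.00 | 12 |
| gamma | 0.417 | 25 |
| gamma | 1.04 | 25 |
| gamma | 2.08 | 22 |
| gamma | 3.00 | 17 |
| gamma | 4.00 | 14 |

(standard deviation of a reading: 2 percentage points)

- autumn: at 8.0 d raise the temperature by 20 K, then wait 15 d
- winter: change nothing and wait 15 d more
- spring: at 8.0 d take out 90% of the target then present, then wait 15 d
- dusk: at 8.0 d add partner, 100% of the amount charged, then wait 15 d

- target, in percent of the starting material first charged, at 8.0 d
- the option that brings most further target ("none" if no option brings more than 2 percentage points) (autumn / winter / spring / dusk / none)
- target present, with what was taken out counted in, in percent of the starting material first charged, after autumn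
- target present, with what was taken out counted in, in percent of the starting material first charged, after spring

- percentages count the starting material that a species holds: one side product counts as two
- target taken out counts as made
- the numbers in the tables scatter with a standard deviation of 2 percentage points
- on the list of suspects stand: starting material + partner -> target; second substrate + partner -> second product; third substrate + partner -> third product; starting material + target -> side product; third substrate + protic impurity -> quenched substrate; second substrate <-> dormant form
- additions bring no volume worth counting
- the earlier runs do not show what temperature does; that part of a forecast is a guess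

**Loss constant.** Target falls after its plateau, and I took the fall to be pseudo-first-order in target, with a rate proportional to the fraction of starting material left. I read the constant from gamma, leaving the eta readings out. Target went from 25% to 14% between 1.04 d and 4.00 d, a rate of 0.196 d⁻¹. Each loss takes one starting material with one target, so the fraction left is one minus twice the target ever made, plus the target standing. The total made stands in no reading, so I put the plateau reading in its place; target is also lost during the rise, so a fraction reckoned this way errs high. That gave 69.5% at mid-fall, and so the loss constant, the rate per unit fraction of starting material left, 0.282 d⁻¹.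

**The bracket.** I started in eta from 20% at 4.00 d, a reading with its scatter. On that balance, with the plateau standing for the total made, I reckoned starting material there at 64.0%, and at 44.0% with target gone; both figures err high and neither is a true floor. The loss constant rests on the same balance, so I used them only together. Holding the lower fraction gave the upper end of my bracket, 12.2%; holding the higher gave its lower end, 9.72%. These ends are estimates on that balance, not proven bounds. The eta reading at 8.00 d, unused so far, was 12%.

**The forecast.** It gave 12% (10% to 14%), inside my bracket. It chose dusk, saying: “This is a modest gain, borderline, yet the best option.” For autumn it gave 1% (0% to 3%) and for spring 11% (9% to 13%).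

**The result.** The flask gave 10.7%, inside the bracket, with dusk best at a gain of 26 percentage points, autumn 0.0973% and spring 9.83%. Starting material + partner → target did half its turnover by 0.0624 d, and partner stood at 0.156% of its charge at 0.800 d. From then until 8.00 d, target went from 29.5% to 10.7% while side product rose from 8.19% to 45.9%. The flask held 50.6% starting material at 4.00 d, less than my 64.0%. With starting material at 43.3%, the loss constant put winter's loss at 9 points; the simulation lost 8.5 points.

    starting material + partner → target (k = 25.0 M⁻¹ h⁻¹, Ea = 72.0 kJ mol⁻¹)
    second substrate + partner → second product (k = 0.926 M⁻¹ h⁻¹, Ea = 76.0 kJ mol⁻¹)
    third substrate + partner → third product (k = 24.5 M⁻¹ h⁻¹, Ea = 83.0 kJ mol⁻¹)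
    starting material + target → side product (k = 1.16 M⁻¹ h⁻¹, Ea = 61.0 kJ mol⁻¹)
    third substrate + protic impurity → quenched substrate (k = 8.26 M⁻¹ h⁻¹, Ea = 59.0 kJ mol⁻¹)
    second substrate ⇌ dormant form (K = 0.482, k = 0.504 h⁻¹, Ea = 110 kJ mol⁻¹, ΔH = −3.00 kJ mol⁻¹)
    (constants at 70 °C)

**Second flask.** The neighbour charged with 2.8 mM of partner should, in proportion, plateau at 11.2%, and I held its starting material at 88.8%, the figure the balance gives at that plateau. The loss constant then gave 2.54% over the same span from 2.08 d. The simulation gave 2.37% at 8.00 d.

Readings and results are simulated for an exercise, noise included.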